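**Plan**

- Ring A (C5–C10) has oxygen on C6 and C8 on either side of C7 and a quaternary C10 next to the carbon-substituted C5. This is the pattern of a 5,5-disubstituted cyclohexane-1,3-dione with a carboxyl on C4, so after removing the acetate, the angelate and the C11 hydroxyl, the retrosynthesis cuts lactone ring B at O6–C12 and C7–C11 and ring A at C5–C10 and C6–C7.
- Forward: enone by olefination; ring A by a one-pot Michael–Claisen annulation with dimethyl malonate; ester to C5 carbinol and dione to transposed enone; epoxidation and Wharton shift give the C6 alcohol; bromohydrin, epoxide and Grignard chemistry put C11–C13 on C7 and oxygen on C8; ring B closes by oxidative lactonisation; isopropenyl, vinyl, C11–OH and the two esters follow.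
- Stereochemistry: C10 from the amine-catalysed conjugate addition; C5 by equilibration next to it; C6 by epoxidation anti to the C5 substituent; C7 and C8 by trans-diaxial additions in a ring anchored by its equatorial C5 and C10 groups; C11 by hydroxylation of the lactone enolate on its convex face.

Key step: step 2

**Remarks on the chemistry**

- Atom labels are those of the elemane skeleton: ring A = C5–C10; lactone ring B = C6–O–C12–C11–C7; C4 = central isopropenyl carbon.
- Assumption: the quinidine-derived primary amine is taken to give the (S)-configured quaternary carbon of 5; if the facial sense is the reverse, its quinine-derived pseudo-enantiomer is used under the same conditions.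
- C5 equilibrates in 6 and 7 and is fixed in step 4; any minor C5 epimer is to be removed at 10.
- 8 and 9 are carried as C6 epimers and 16–21 as C11 epimers; both centres are later destroyed or planarised.

**Route**

Step 1
Reactants: 1 1,1-dimethoxypropan-2-one; 2 diethyl (2-oxopropyl)phosphonate
Product: 3 (E)-5,5-dimethoxy-4-methylpent-3-en-2-one
Conditions: NaH, THF, 0 → 65 °C; E isomer collected by distillation
Reagents that add atoms: none
Why: Horner–Wadsworth–Emmons olefination of the activated α,α-dialkoxy ketone by the stabilised phosphonate anion should give the trisubstituted enone, the E isomer prevailing because the bulkier dimethoxymethyl group settles trans to the acetyl group.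

Step 2
Reactants: 3 (E)-5,5-dimethoxy-4-methylpent-3-en-2-one; 4 dimethyl malonate
Product: 6 methyl (1R,2S)-2-(dimethoxymethyl)-2-methyl-4,6-dioxocyclohexane-1-carboxylate, via keto diester 5 (not isolated)
Conditions: (i) 9-amino-9-deoxy-epi-quinidine (20 mol %), salicylic acid (40 mol %), toluene, 9 kbar, 25 °C; (ii) NaOMe, MeOH, 0 → 25 °C; then 1 M HCl
Reagents that add atoms: none
Why: Proposed new method: the primary amine condenses with the ketone of 3 to an iminium ion whose fully substituted β-carbon (C10), further activated inductively by the acetal, is attacked under high pressure by the central malonate carbon (C5), and after hydrolysis methoxide equilibrates keto diester 5 to its methyl-side enolate (C7), which adds to one malonate ester (C6) and expels methoxide. The closest known reactions are the dimedone synthesis from mesityl oxide and malonate and the high-pressure, primary-amine-catalysed conjugate additions to β,β-disubstituted enones; what is untested is the carry-over of enantiopurity through the basic ring closure. Ring A forms by a 6-(enolendo)-exo-trig Claisen (Dieckmann-type) acylation that becomes irreversible when the product is deprotonated to its vinylogous carboxylate. C10 is set by the catalyst, whose cinchona scaffold blocks one face of the iminium ion, and C5, flanked by ester and ketone, equilibrates to the epimer with the ester trans to the bulkier dimethoxymethyl group. The step needs 1,4- rather than 1,2-attack, which iminium activation and the soft malonate provide; closure from C7 rather than C9, since only the methyl-side enolate reaches an ester through a six-membered transition state; and ring closure faster than retro-Michael cleavage, which is favoured by running the Claisen stage at or below room temperature.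

Step 3
Reactants: 6 methyl (1R,2S)-2-(dimethoxymethyl)-2-methyl-4,6-dioxocyclohexane-1-carboxylate
Product: 7 methyl (1R,6S)-6-(dimethoxymethyl)-4-methoxy-6-methyl-2-oxocyclohex-3-ene-1-carboxylate
Conditions: MeOH, p-toluenesulfonic acid (5 mol %), 3 Å molecular sieves, 45 °C
Reagents that add atoms: methanol, CO
Why: Acid-catalysed enol etherification of the vinylogous acid under equilibrating conditions should place the methoxy group on O8, the unhindered carbonyl remote from C5, leaving the C6 ketone as a β-keto ester, while the dimethyl acetal is unchanged in methanol and C5 stays under thermodynamic control.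

Step 4
Reactants: 7 methyl (1R,6S)-6-(dimethoxymethyl)-4-methoxy-6-methyl-2-oxocyclohex-3-ene-1-carboxylate
Product: 8 methyl (1R,6S)-6-(dimethoxymethyl)-2-hydroxy-4-methoxy-6-methylcyclohex-3-ene-1-carboxylate (C2 epimers)
Conditions: NaBH4, CeCl3·7H2O, MeOH, −20 °C; NaHCO3 work-up
Reagents that add atoms: none
Why: Luche reduction should deliver hydride 1,2 to the C6 ketone without touching the ester or the enol ether, the new carbinol configuration being irrelevant because this oxygen is lost in the next step, while C5 is frozen once it is no longer flanked by a ketone.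

Step 5
Reactants: 8 methyl (1R,6S)-6-(dimethoxymethyl)-2-hydroxy-4-methoxy-6-methylcyclohex-3-ene-1-carboxylate
Product: 10 (4S,5S)-5-(dimethoxymethyl)-4-(2-hydroxypropan-2-yl)-5-methylcyclohex-2-en-1-one, via enol ether diol 9 (not isolated)
Conditions: MeMgBr (6 equiv), THF, 0 → 25 °C; then 0.5 M aq. oxalic acid, THF, 0 °C, brief
Reagents that add atoms: methylmagnesium bromide, C[Mg]Br
Why: Double Grignard addition turns the ester into the tertiary carbinol that will become the isopropenyl group, and mild aqueous acid then ionises the 3-methoxy allylic alcohol and hydrolyses it to the transposed enone (Stork–Danheiser transposition), which places the carbonyl on C8 and the alkene at C6–C7.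

Step 6
Reactants: 10 (4S,5S)-5-(dimethoxymethyl)-4-(2-hydroxypropan-2-yl)-5-methylcyclohex-2-en-1-one
Product: 11 4-(dimethoxymethyl)-5-(2-hydroxypropan-2-yl)-4-methyl-7-oxabicyclo[4.1.0]heptan-2-one (epoxide oxygen trans to the hydroxypropyl group)
Conditions: t-BuOOH (decane solution), 1,8-diazabicyclo[5.4.0]undec-7-ene, CH2Cl2, 0 → 25 °C
Reagents that add atoms: tert-butyl hydroperoxide, CC(C)(C)OO
Why: Weitz–Scheffer nucleophilic epoxidation should add the hydroperoxide to C6 from the face opposite both the neighbouring equatorial hydroxypropyl group and the axial C10 methyl, so that the epoxide oxygen, the future lactone oxygen on C6, ends trans to the C5 substituent, and the weak amine base avoids retro-aldol loss of acetone.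

Step 7
Reactants: 11 4-(dimethoxymethyl)-5-(2-hydroxypropan-2-yl)-4-methyl-7-oxabicyclo[4.1.0]heptan-2-one
Product: 12 5-(dimethoxymethyl)-6-(2-hydroxypropan-2-yl)-5-methylcyclohex-2-en-1-ol (hydroxyl trans to the hydroxypropyl group)
Conditions: N2H4·H2O (3 equiv), AcOH (0.2 equiv), MeOH, 0 → 25 °C
Reagents that add atoms: none
Why: In the Wharton transposition the epoxy hydrazone collapses with loss of nitrogen to the allylic alcohol, which moves the alkene to C7–C8 and leaves the C6–O bond and its configuration untouched.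

Step 8
Reactants: 12 5-(dimethoxymethyl)-6-(2-hydroxypropan-2-yl)-5-methylcyclohex-2-en-1-ol
Product: 14 4-(dimethoxymethyl)-3-(2-hydroxypropan-2-yl)-4-methyl-7-oxabicyclo[4.1.0]heptan-2-ol (epoxide oxygen trans to the C2 hydroxyl), via bromohydrin 13 (not isolated)
Conditions: N-bromosuccinimide, THF/H2O (3:1), 0 °C; then K2CO3, MeOH, 25 °C
Reagents that add atoms: water, O
Why: Bromohydrin formation and base closure are used because, with the hydroxypropyl and dimethoxymethyl groups equatorial and the C10 methyl axial, bromonium formation on the face away from that methyl and trans-diaxial opening by water at C8 (Fürst–Plattner rule, and the carbon remote from the electron-withdrawing C6 oxygen) should give the 7-bromo-8-ol, whose anti-periplanar alkoxide displaces bromide to put the epoxide on the face opposite the C6 hydroxyl.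

Step 9
Reactants: 14 4-(dimethoxymethyl)-3-(2-hydroxypropan-2-yl)-4-methyl-7-oxabicyclo[4.1.0]heptan-2-ol
Product: 15 5-(dimethoxymethyl)-4-(2-hydroxypropan-2-yl)-5-methyl-2-(prop-1-en-2-yl)cyclohexane-1,3-diol (isopropenyl cis to the C3 hydroxyl and trans to the C1 hydroxyl)
Conditions: isopropenylmagnesium bromide (5 equiv), CuI (20 mol %), THF, −30 → 0 °C
Reagents that add atoms: isopropenylmagnesium bromide, CC(=C)[Mg]Br
Why: Copper-catalysed Grignard opening of the epoxide by trans-diaxial attack (Fürst–Plattner rule) in the conformationally anchored ring should bring the isopropenyl group to C7 on the face of the C6 hydroxyl and leave the C8 hydroxyl axial and trans to it, since attack at C8 would need a ring flip that puts the two largest groups axial.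

Step 10
Reactants: 15 5-(dimethoxymethyl)-4-(2-hydroxypropan-2-yl)-5-methyl-2-(prop-1-en-2-yl)cyclohexane-1,3-diol
Product: 16 5-(dimethoxymethyl)-2-(1-hydroxypropan-2-yl)-4-(2-hydroxypropan-2-yl)-5-methylcyclohexane-1,3-diol (side-chain epimers)
Conditions: BH3·THF (5 equiv), THF, 0 → 25 °C; then NaOH, H2O2, 0 °C
Reagents that add atoms: hydrogen peroxide, OO
Why: Anti-Markovnikov hydroboration–oxidation of the 1,1-disubstituted alkene gives the primary alcohol on C12, and the new C11 centre may form as a mixture because it is later planarised as an enolate.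

Step 11
Reactants: 16 5-(dimethoxymethyl)-2-(1-hydroxypropan-2-yl)-4-(2-hydroxypropan-2-yl)-5-methylcyclohexane-1,3-diol
Product: 17 6-(dimethoxymethyl)-4-hydroxy-7-(2-hydroxypropan-2-yl)-3,6-dimethylhexahydro-1-benzofuran-2(3H)-one (cis-fused; C3 epimers; ring stereocentres as in 25)
Conditions: (2,2,6,6-tetramethylpiperidin-1-yl)oxyl (20 mol %), PhI(OAc)2 (2.5 equiv), CH2Cl2, 25 °C
Reagents that add atoms: none
Why: In this oxidative lactonisation the primary alcohol is oxidised selectively to the aldehyde, which can form a lactol only with the cis C6 hydroxyl (the C8 hydroxyl is trans-diaxial to the side chain), and the lactol is oxidised further to the cis-fused γ-lactone.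

Step 12
Reactants: 17 6-(dimethoxymethyl)-4-hydroxy-7-(2-hydroxypropan-2-yl)-3,6-dimethylhexahydro-1-benzofuran-2(3H)-one
Product: 18 4-[(tert-butyldimethylsilyl)oxy]-6-(dimethoxymethyl)-7-(2-hydroxypropan-2-yl)-3,6-dimethylhexahydro-1-benzofuran-2(3H)-one
Conditions: t-BuMe2SiCl, imidazole, 4-(dimethylamino)pyridine (10 mol %), DMF, 45 °C
Reagents that add atoms: tert-butyldimethylsilyl chloride, CC(C)(C)[Si](C)(C)Cl
Why: Silylation takes the only secondary hydroxyl, the congested tertiary carbinol being inert under imidazole conditions, so the C8 oxygen is masked for the dehydration and the strong-base steps that follow.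

Step 13
Reactants: 18 4-[(tert-butyldimethylsilyl)oxy]-6-(dimethoxymethyl)-7-(2-hydroxypropan-2-yl)-3,6-dimethylhexahydro-1-benzofuran-2(3H)-one
Product: 19 4-[(tert-butyldimethylsilyl)oxy]-6-(dimethoxymethyl)-3,6-dimethyl-7-(prop-1-en-2-yl)hexahydro-1-benzofuran-2(3H)-one
Conditions: Burgess reagent (MeO2CN–SO2NEt3 inner salt), toluene, 50 °C
Reagents that add atoms: none
Why: Burgess dehydration (syn elimination through the sulfamate ester) should give the isopropenyl group, because the alternative tetrasubstituted alkene toward C5 would suffer severe allylic strain against the quaternary C10 and against C6.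

Step 14
Reactants: 19 4-[(tert-butyldimethylsilyl)oxy]-6-(dimethoxymethyl)-3,6-dimethyl-7-(prop-1-en-2-yl)hexahydro-1-benzofuran-2(3H)-one
Product: 20 4-[(tert-butyldimethylsilyl)oxy]-3,6-dimethyl-2-oxo-7-(prop-1-en-2-yl)octahydro-1-benzofuran-6-carbaldehyde
Conditions: pyridinium p-toluenesulfonate (20 mol %), acetone/H2O (10:1), 56 °C
Reagents that add atoms: water, O
Why: Acetal hydrolysis with a weak acid should unmask the neopentyl aldehyde without cleaving the hindered silyl ether or protonating the isopropenyl group, and the aldehyde has no α-hydrogen and cannot epimerise.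

Step 15
Reactants: 20 4-[(tert-butyldimethylsilyl)oxy]-3,6-dimethyl-2-oxo-7-(prop-1-en-2-yl)octahydro-1-benzofuran-6-carbaldehyde
Product: 21 4-[(tert-butyldimethylsilyl)oxy]-6-ethenyl-3,6-dimethyl-7-(prop-1-en-2-yl)hexahydro-1-benzofuran-2(3H)-one
Conditions: Ph3PCH3Br, KN(SiMe3)2, THF, 0 °C; then 20, −78 → 25 °C
Reagents that add atoms: methyltriphenylphosphonium bromide, C[P+](c1ccccc1)(c1ccccc1)c1ccccc1.[Br-]
Why: Wittig methylenation of the aldehyde, which is far more electrophilic than the lactone, installs the C10 vinyl group.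

Step 16
Reactants: 21 4-[(tert-butyldimethylsilyl)oxy]-6-ethenyl-3,6-dimethyl-7-(prop-1-en-2-yl)hexahydro-1-benzofuran-2(3H)-one
Product: 22 4-[(tert-butyldimethylsilyl)oxy]-6-ethenyl-3-hydroxy-3,6-dimethyl-7-(prop-1-en-2-yl)hexahydro-1-benzofuran-2(3H)-one (all stereocentres as in 25)
Conditions: KN(SiMe3)2, THF, −78 °C; then 2-(benzenesulfonyl)-3-phenyloxaziridine, −78 °C; aq. NH4Cl
Reagents that add atoms: 2-(benzenesulfonyl)-3-phenyloxaziridine, O=S(=O)(c1ccccc1)N1OC1c1ccccc1
Why: Enolate hydroxylation with the Davis oxaziridine should occur on the convex face of the cis-fused lactone enolate, syn to H7 and away from ring A, which places the hydroxyl as required and the methyl on the concave side.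

Step 17
Reactants: 22 4-[(tert-butyldimethylsilyl)oxy]-6-ethenyl-3-hydroxy-3,6-dimethyl-7-(prop-1-en-2-yl)hexahydro-1-benzofuran-2(3H)-one
Product: 23 4-[(tert-butyldimethylsilyl)oxy]-6-ethenyl-3,6-dimethyl-2-oxo-7-(prop-1-en-2-yl)octahydro-1-benzofuran-3-yl (2Z)-2-methylbut-2-enoate
Conditions: LiN(SiMe3)2, THF, −78 °C; then angelic anhydride, −78 → 0 °C; aq. NH4Cl
Reagents that add atoms: angelic anhydride, C/C=C(C)\C(=O)OC(=O)/C(C)=C\C
Why: O-Acylation of the lithium alkoxide of the tertiary α-hydroxy lactone with the anhydride at low temperature avoids the nucleophilic catalysts and heat that isomerise angelates to tiglates.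

Step 18
Reactants: 23 4-[(tert-butyldimethylsilyl)oxy]-6-ethenyl-3,6-dimethyl-2-oxo-7-(prop-1-en-2-yl)octahydro-1-benzofuran-3-yl (2Z)-2-methylbut-2-enoate
Product: 24 6-ethenyl-4-hydroxy-3,6-dimethyl-2-oxo-7-(prop-1-en-2-yl)octahydro-1-benzofuran-3-yl (2Z)-2-methylbut-2-enoate
Conditions: HF·pyridine, pyridine, THF, 0 → 25 °C
Reagents that add atoms: none
Why: Fluoride-mediated desilylation under buffered acidic conditions should free the C8 hydroxyl without acyl migration or lactone opening.

Step 19
Reactants: 24 6-ethenyl-4-hydroxy-3,6-dimethyl-2-oxo-7-(prop-1-en-2-yl)octahydro-1-benzofuran-3-yl (2Z)-2-methylbut-2-enoate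
Product: 25 (3S,3aR,4S,6R,7R,7aS)-4-(acetyloxy)-6-ethenyl-3,6-dimethyl-2-oxo-7-(prop-1-en-2-yl)octahydro-1-benzofuran-3-yl (2Z)-2-methylbut-2-enoate (CNP0140071.1)
Conditions: Ac2O, pyridine, 4-(dimethylamino)pyridine (10 mol %), CH2Cl2, 25 °C
Reagents that add atoms: acetic anhydride, CC(=O)OC(C)=O
Why: Amine-catalysed acetylation of the one remaining secondary alcohol completes the target.

**Compound list**

1 | 1,1-dimethoxypropan-2-one | CC(=O)C(OC)OC | starting material
2 | diethyl (2-oxopropyl)phosphonate | CCOP(=O)(CC(C)=O)OCC | starting material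
3 | (E)-5,5-dimethoxy-4-methylpent-3-en-2-one | CC(=O)/C=C(\C)C(OC)OC | intermediate
4 | dimethyl malonate | COC(=O)CC(=O)OC | starting material
5 | dimethyl 2-[(2S)-1,1-dimethoxy-2-methyl-4-oxopentan-2-yl]propanedioate (not isolated) | COC(OC)[C@@](C(C(=O)OC)C(=O)OC)(C)CC(C)=O | intermediate
6 | methyl (1R,2S)-2-(dimethoxymethyl)-2-methyl-4,6-dioxocyclohexane-1-carboxylate (diketo tautomer drawn) | COC(OC)[C@@]1(C)CC(=O)CC(=O)[C@@H]1C(=O)OC | intermediate
7 | methyl (1R,6S)-6-(dimethoxymethyl)-4-methoxy-6-methyl-2-oxocyclohex-3-ene-1-carboxylate | COC(OC)[C@@]1(C)CC(OC)=CC(=O)[C@@H]1C(=O)OC | intermediate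
8 | methyl (1R,6S)-6-(dimethoxymethyl)-2-hydroxy-4-methoxy-6-methylcyclohex-3-ene-1-carboxylate, C2 epimers | COC(OC)[C@@]1(C)CC(OC)=CC(O)[C@@H]1C(=O)OC | intermediate
9 | 2-[(1R,6S)-6-(dimethoxymethyl)-2-hydroxy-4-methoxy-6-methylcyclohex-3-en-1-yl]propan-2-ol, C2 epimers (not isolated) | COC(OC)[C@@]1(C)CC(OC)=CC(O)[C@@H]1C(C)(C)O | intermediate
10 | (4S,5S)-5-(dimethoxymethyl)-4-(2-hydroxypropan-2-yl)-5-methylcyclohex-2-en-1-one | COC(OC)[C@@]1(C)CC(=O)C=C[C@@H]1C(C)(C)O | intermediate
11 | 4-(dimethoxymethyl)-5-(2-hydroxypropan-2-yl)-4-methyl-7-oxabicyclo[4.1.0]heptan-2-one, epoxide oxygen trans to the hydroxypropyl group | COC(OC)[C@@]1(C)CC(=O)[C@H]2O[C@H]2[C@@H]1C(C)(C)O | intermediate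
12 | 5-(dimethoxymethyl)-6-(2-hydroxypropan-2-yl)-5-methylcyclohex-2-en-1-ol, hydroxyl trans to the hydroxypropyl group | COC(OC)[C@@]1(C)CC=C[C@@H](O)[C@@H]1C(C)(C)O | intermediate
13 | 2-bromo-5-(dimethoxymethyl)-4-(2-hydroxypropan-2-yl)-5-methylcyclohexane-1,3-diol, Br cis to the C3 hydroxyl and trans to the C1 hydroxyl (not isolated) | COC(OC)[C@@]1(C)C[C@H](O)[C@@H](Br)[C@@H](O)[C@@H]1C(C)(C)O | intermediate
14 | 4-(dimethoxymethyl)-3-(2-hydroxypropan-2-yl)-4-methyl-7-oxabicyclo[4.1.0]heptan-2-ol, epoxide oxygen trans to the C2 hydroxyl | COC(OC)[C@@]1(C)C[C@@H]2O[C@@H]2[C@@H](O)[C@@H]1C(C)(C)O | intermediate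
15 | 5-(dimethoxymethyl)-4-(2-hydroxypropan-2-yl)-5-methyl-2-(prop-1-en-2-yl)cyclohexane-1,3-diol, isopropenyl cis to the C3 hydroxyl and trans to the C1 hydroxyl | COC(OC)[C@@]1(C)C[C@H](O)[C@@H](C(C)=C)[C@@H](O)[C@@H]1C(C)(C)O | intermediate
16 | 5-(dimethoxymethyl)-2-(1-hydroxypropan-2-yl)-4-(2-hydroxypropan-2-yl)-5-methylcyclohexane-1,3-diol, side-chain epimers | COC(OC)[C@@]1(C)C[C@H](O)[C@@H](C(C)CO)[C@@H](O)[C@@H]1C(C)(C)O | intermediate
17 | 6-(dimethoxymethyl)-4-hydroxy-7-(2-hydroxypropan-2-yl)-3,6-dimethylhexahydro-1-benzofuran-2(3H)-one, cis-fused, C3 epimers | COC(OC)[C@@]1(C)C[C@H](O)[C@@H]2[C@@H](OC(=O)C2C)[C@@H]1C(C)(C)O | intermediate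
18 | 4-[(tert-butyldimethylsilyl)oxy]-6-(dimethoxymethyl)-7-(2-hydroxypropan-2-yl)-3,6-dimethylhexahydro-1-benzofuran-2(3H)-one, C3 epimers | COC(OC)[C@@]1(C)C[C@H](O[Si](C)(C)C(C)(C)C)[C@@H]2[C@@H](OC(=O)C2C)[C@@H]1C(C)(C)O | intermediate
19 | 4-[(tert-butyldimethylsilyl)oxy]-6-(dimethoxymethyl)-3,6-dimethyl-7-(prop-1-en-2-yl)hexahydro-1-benzofuran-2(3H)-one, C3 epimers | COC(OC)[C@@]1(C)C[C@H](O[Si](C)(C)C(C)(C)C)[C@@H]2[C@@H](OC(=O)C2C)[C@@H]1C(C)=C | intermediate
20 | 4-[(tert-butyldimethylsilyl)oxy]-3,6-dimethyl-2-oxo-7-(prop-1-en-2-yl)octahydro-1-benzofuran-6-carbaldehyde, C3 epimers | O=C[C@@]1(C)C[C@H](O[Si](C)(C)C(C)(C)C)[C@@H]2[C@@H](OC(=O)C2C)[C@@H]1C(C)=C | intermediate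
21 | 4-[(tert-butyldimethylsilyl)oxy]-6-ethenyl-3,6-dimethyl-7-(prop-1-en-2-yl)hexahydro-1-benzofuran-2(3H)-one, C3 epimers | C=C[C@@]1(C)C[C@H](O[Si](C)(C)C(C)(C)C)[C@@H]2[C@@H](OC(=O)C2C)[C@@H]1C(C)=C | intermediate
22 | 4-[(tert-butyldimethylsilyl)oxy]-6-ethenyl-3-hydroxy-3,6-dimethyl-7-(prop-1-en-2-yl)hexahydro-1-benzofuran-2(3H)-one, stereocentres as in 25 | C=C[C@@]1(C)C[C@H](O[Si](C)(C)C(C)(C)C)[C@@H]2[C@@H](OC(=O)[C@@]2(C)O)[C@@H]1C(C)=C | intermediate
23 | 4-[(tert-butyldimethylsilyl)oxy]-6-ethenyl-3,6-dimethyl-2-oxo-7-(prop-1-en-2-yl)octahydro-1-benzofuran-3-yl (2Z)-2-methylbut-2-enoate | C=C[C@@]1(C)C[C@H](O[Si](C)(C)C(C)(C)C)[C@@H]2[C@@H](OC(=O)[C@@]2(C)OC(=O)/C(C)=C\C)[C@@H]1C(C)=C | intermediate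
24 | 6-ethenyl-4-hydroxy-3,6-dimethyl-2-oxo-7-(prop-1-en-2-yl)octahydro-1-benzofuran-3-yl (2Z)-2-methylbut-2-enoate | C=C[C@@]1(C)C[C@H](O)[C@@H]2[C@@H](OC(=O)[C@@]2(C)OC(=O)/C(C)=C\C)[C@@H]1C(C)=C | intermediate
25 | (3S,3aR,4S,6R,7R,7aS)-4-(acetyloxy)-6-ethenyl-3,6-dimethyl-2-oxo-7-(prop-1-en-2-yl)octahydro-1-benzofuran-3-yl (2Z)-2-methylbut-2-enoate (CNP0140071.1) | C=C[C@@]1(C)C[C@H](OC(C)=O)[C@@H]2[C@@H](OC(=O)[C@@]2(C)OC(=O)/C(C)=C\C)[C@@H]1C(=C)C | target

**Step count and risks**

Total: 19 steps. Longest linear sequence: 19 steps (from 1 and 2).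

Steps most likely to fail:

1. Step 2 (labelled). The enantiomeric purity created in the conjugate addition may be eroded by retro-Michael cleavage and re-addition while methoxide closes the ring, or the hindered enone may not form a reactive iminium ion at all. Fallback, from 3 and 4 back to 6: the two are combined under plain dimedone conditions (NaOMe, MeOH, reflux, then acid). This gives 6 together with its mirror image, methyl (1S,2R)-2-(dimethoxymethyl)-2-methyl-4,6-dioxocyclohexane-1-carboxylate F1, as the racemate. The acidic dione is then resolved by fractional crystallisation with quinine from acetone: the quininium enolate of 6 F2 is collected and the quininium enolate of the (1S,2R)-enantiomer F3 is left in the mother liquor (if the solubilities are the other way round, 6 is taken from the mother liquor). Partition of F2 between dilute HCl and ethyl acetate returns 6.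

2. Step 9. The Grignard reagent may attack C8 instead of C7, or the epoxide may migrate (Payne-type) under the alkoxide-rich conditions before it is opened. Fallback, from 12 back to 18: the C7–C11 bond is made by a tethered radical cyclisation instead. Selective O-alkylation of the secondary hydroxyl (NaH, propargyl bromide, THF) gives the propargyl ether of 12 F6. N-Bromosuccinimide in aqueous THF gives, by the same diaxial course as in step 8, the 7-bromo-8-ol F7. Bu3SnH with azobisisobutyronitrile in hot benzene closes the C7 radical 5-exo-dig onto the alkyne to the cis-fused 3-methylenetetrahydrofuran F8. Its C8 hydroxyl is silylated (t-BuMe2SiCl, imidazole) to the silyl ether F9, allylic oxidation with CrO3·3,5-dimethylpyrazole gives the α-methylene lactone F10, and hydrogenation (H2, palladium on carbon) of the exocyclic alkene gives 18.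

3. Step 7. The epoxy hydrazone may collapse incompletely, with azine formation and over-reduction competing, as is common for hindered substrates in the Wharton reaction. Fallback, from 11 back to 12: Luche reduction (NaBH4, CeCl3·7H2O, MeOH) gives the epoxy alcohol 4-(dimethoxymethyl)-5-(2-hydroxypropan-2-yl)-4-methyl-7-oxabicyclo[4.1.0]heptan-2-ol F4 (either C8 epimer serves). Its secondary hydroxyl is converted with 1,1'-thiocarbonyldiimidazole into the imidazole-1-carbothioate F5. Bu3SnH with azobisisobutyronitrile in refluxing benzene then generates the C8 radical, which opens the adjacent epoxide; the C6 alkoxyl radical takes up hydrogen and gives 12.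

Further compounds
F1 | step 2 | methyl (1S,2R)-2-(dimethoxymethyl)-2-methyl-4,6-dioxocyclohexane-1-carboxylate (enantiomer of 6) | COC(OC)[C@]1(C)CC(=O)CC(=O)[C@H]1C(=O)OC
F2 | step 2 | quininium enolate of 6 | COC(OC)[C@@]1(C)CC(=O)C=C([O-])[C@@H]1C(=O)OC.COC1=CC2=C(C=CN=C2C=C1)[C@H]([C@@H]3C[C@@H]4CC[NH+]3C[C@@H]4C=C)O
F3 | step 2 | quininium enolate of F1 | COC(OC)[C@]1(C)CC(=O)C=C([O-])[C@H]1C(=O)OC.COC1=CC2=C(C=CN=C2C=C1)[C@H]([C@@H]3C[C@@H]4CC[NH+]3C[C@@H]4C=C)O
F4 | step 7 | 4-(dimethoxymethyl)-5-(2-hydroxypropan-2-yl)-4-methyl-7-oxabicyclo[4.1.0]heptan-2-ol, C2 epimers | COC(OC)[C@@]1(C)CC(O)[C@H]2O[C@H]2[C@@H]1C(C)(C)O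
F5 | step 7 | O-[4-(dimethoxymethyl)-5-(2-hydroxypropan-2-yl)-4-methyl-7-oxabicyclo[4.1.0]heptan-2-yl] 1H-imidazole-1-carbothioate | COC(OC)[C@@]1(C)CC(OC(=S)n2ccnc2)[C@H]3O[C@H]3[C@@H]1C(C)(C)O
F6 | step 9 | 2-[6-(dimethoxymethyl)-6-methyl-2-(prop-2-yn-1-yloxy)cyclohex-3-en-1-yl]propan-2-ol (propargyl ether of 12) | COC(OC)[C@@]1(C)CC=C[C@@H](OCC#C)[C@@H]1C(C)(C)O
F7 | step 9 | 2-bromo-5-(dimethoxymethyl)-4-(2-hydroxypropan-2-yl)-5-methyl-3-(prop-2-yn-1-yloxy)cyclohexan-1-ol | COC(OC)[C@@]1(C)C[C@H](O)[C@@H](Br)[C@@H](OCC#C)[C@@H]1C(C)(C)O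
F8 | step 9 | 6-(dimethoxymethyl)-7-(2-hydroxypropan-2-yl)-6-methyl-3-methylideneoctahydro-1-benzofuran-4-ol (cis-fused) | COC(OC)[C@@]1(C)C[C@H](O)[C@@H]2[C@@H](OCC2=C)[C@@H]1C(C)(C)O
F9 | step 9 | 2-{4-[(tert-butyldimethylsilyl)oxy]-6-(dimethoxymethyl)-6-methyl-3-methylideneoctahydro-1-benzofuran-7-yl}propan-2-ol | COC(OC)[C@@]1(C)C[C@H](O[Si](C)(C)C(C)(C)C)[C@@H]2[C@@H](OCC2=C)[C@@H]1C(C)(C)O
F10 | step 9 | 4-[(tert-butyldimethylsilyl)oxy]-6-(dimethoxymethyl)-7-(2-hydroxypropan-2-yl)-6-methyl-3-methylidenehexahydro-1-benzofuran-2(3H)-one | COC(OC)[C@@]1(C)C[C@H](O[Si](C)(C)C(C)(C)C)[C@@H]2[C@@H](OC(=O)C2=C)[C@@H]1C(C)(C)O
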